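**Remarks on the chemistry**

- Halimane numbering is used for every intermediate; the target is (4S,6S,8S,9R). The precursor and the product of the key step carry this configuration at all four centres, so no structure needs correcting.
- Two design changes are made. O12 carries TBS (not a bulkier silyl group) so that this primary ether can be cleaved before the hindered O6 ether. Ring B is built by catalytic asymmetric conjugate addition to an achiral enone, because a symmetric 1,3-dione offers no source of absolute configuration.
- The allylic alcohol is used as its (Z) isomer; the reason is given at step 12.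
- Abbreviations: TBS = tert-butyldimethylsilyl, TES = triethylsilyl, TMS = trimethylsilyl, PMB = 4-methoxybenzyl, Tf = trifluoromethanesulfonyl.

## Structural features

The target is a halimane-type bicycle in which rings A and B are fused through the tetrasubstituted C5=C10 alkene. Ring A holds the C3 ketone and the quaternary C4, which bears a methyl group and the C19 methylene esterified with 3-(4-hydroxyphenyl)propanoic acid. Ring B holds the allylic C6 carbinol, the C8 methine with its methyl group, and the quaternary C9 with a methyl group and the C11–C12 chain that ends at the β-carbon of a butenolide. C8 and C9 are contiguous with their methyl groups cis. C4 and C6 both sit on sp2 C5, and C4 has no stereocentre next to it, so its relation to C8/C9 must be relayed across the alkene. Fragile points are the butenolide (base), the allylic C6 alcohol (ionisation), the phenol, and the free C19 ketol stage (retro-aldol). The real difficulty is the pair of quaternary carbons C4 and C9 flanking a fully substituted alkene, together with the remote control of C4. The key step exploits the fact that C1 is β to the C3 carbonyl and bonded to alkene carbon C10: a C3 cyclopropanol is a latent C1 homoenolate that can be joined to a C10 enol triflate to close ring A.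

## Logic of the disconnections

**C12–C13 and two O–Si bonds (40 ⇒ 39 ⇒ 36 + 37).** The butenolide is the most base-sensitive unit and its β-carbon is an sp2 centre bonded to a primary sp3 carbon, so the cut is made there and the ring arrives intact as 37. 36 comes from 34 through 35 by unmasking and iodinating O12. The gain is that the whole side chain shrinks to a two-carbon silyl ether carried from the start. The demand is that organozinc 38 forms and couples beside the C3 ketone and the ester, and that the last step frees O6 and the phenol without base.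

**C19 O–acyl bond (34 ⇒ 30 + 33; 33 ⇐ 31).** The aryl ester would not survive enolate, hydride and organometallic steps, so O19 travels as a PMB ether and is acylated once ring A exists. The gain is a commercial acid protected in one step. The demand is that acylation of ketol 30 outruns retro-aldol loss of C19.

**C1–C10 (29 ⇒ 28), the key cut.** Cutting the bond between the β-carbon of the ketone and the alkene carbon opens ring A and leaves a cyclopropanol and an enol triflate on an intact ring B. The gain is one ring, with both quaternary centres and all four stereocentres settled before the closure. The demand is reductive elimination ahead of β-hydride elimination at a crowded alkenyl palladium centre.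

**Cyclopropane C–C bonds and the C3 oxygen (28 ⇒ 26 ⇒ 25 ⇒ 24).** The cyclopropanol is traced to a silyl enol ether, a methyl ketone and then a vinyl group on C4. The gain is that C1–C3 derive from a simple vinyl group plus one methylene. The demand is Markovnikov oxidation of a neopentyl vinyl group, and enolisation that can only go toward the methyl group because C4 is quaternary.

**C6–H and O10–S (24 ⇒ 23 ⇒ 22 ⇒ 18).** The C6 carbinol and the C10 triflate are both taken back to the 1,3-dione 18. The gain is a symmetrical oxidation pattern that a sigmatropic shift can deliver. The demand is to place the triflate on the more hindered oxygen; this is met by transient silylation of O6 and γ-deprotonation (19–21). C6 is then set by a reagent-controlled reduction.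

**C4–C5 (18 ⇒ 17 ⇒ 16 + 6).** The quaternary C4 is cut from C5 by a retro-Claisen step to the allyl vinylogous ester 17, itself from dione 16 and alcohol 6. The gain is that C4 with its methyl, oxymethyl and vinyl groups comes from a four-carbon alcohol. The demand is facial selectivity at C5, which fixes C4 relative to C8/C9; this is the least secure element.

**Ring B (16 ⇒ 15 ⇒ 14 ⇒ 13 ⇒ 11 + 8 ⇒ 9; 8 ⇐ 7).** The C6 oxygen is removed through epoxy ketone 15 and enone 14; the C9–C11 bond is cut to enol ether 11 and triflate 8; the C8–methyl bond is cut to enone 9. The gain is an achiral commercial enone. The demand is catalyst control at C8 and alkylation anti to the C8 methyl group at C9.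

**The allyl unit (6 ⇒ 5 ⇒ 4 ⇒ 2 ⇒ 1).** The C–methyl bond is cut by a retro-carbocupration to ynoate 4, and the ester carbon is cut to alkyne 2. The gain is complete control of the (Z) geometry from a syn addition. The demand is low temperature so that the alkenylcopper does not isomerise.

## Other disconnections considered

**Alternative 1:** The cut is C9–C11, together with the O6–C12 lactone bond.
- Forward step: the cis-diol A1 (ring A in place, C9=C10 alkene, tertiary C5–OH cis to C6–OH) is heated with an orthoacetate ester and a trace of acid. The cyclic ketene acetal undergoes a [3,3] shift that forms C9–C11 on the face of the two oxygens, moves the alkene to C5=C10 and leaves the bridged lactone A2.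
- In its favour: C9 is set suprafacially from the C6 oxygen, so the C6/C9 relationship is stereospecific; the tetrasubstituted alkene is placed without an enol triflate; C11–C12 arrive with O6 internally protected. On these points (coupling of C6 to C9, no transition metal, no β-hydride side path) it is the better plan.
- Against it here: A1 needs the whole bicycle with C4 and the tertiary allylic C5 alcohol already correct, so the C4 problem is only moved upstream. The tethered shift must pass through a boat-like bridged transition state onto a fully substituted alkene terminus next to C8. The tertiary allylic alcohol can ionise under acid. The lactone carbonyl must later be reduced while C3 is oxidised.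
- Comparison: structurally both plans leave C4 to another step; mechanistically the pericyclic step is more predictable than the palladium closure; in step economy the two are about equal after the key step, but A1 should be harder to reach than 28.

**Alternative 2:** The cut is C7–C8 plus C9–C10.
- Forward step: the ring A siloxydiene A3 and (E)-2-methylbut-2-enal A4 undergo a [4+2] cycloaddition under a protonated chiral oxazaborolidine (triflimide salt) to give cycloadduct A5.
- In its favour: it is the most convergent plan. It builds ring B, two C–C bonds and the C8/C9 pair in one step; the cis methyl groups follow from the E geometry of A4; absolute configuration is under reagent control; regiochemistry is electronically matched (nucleophilic C7 to the β-carbon of the enal). In bonds and stereocentres per step it is better than the chosen key step, which forms one bond and no stereocentre.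
- Against it here: the diene hangs on quaternary C4, so its s-cis conformer is strained. A4 is an α,β-disubstituted and therefore slow dienophile. The catalyst must override the C3/C4 centres of A3, a double stereodifferentiation of uncertain sense, and C4 must already be set. Afterwards the enol ether must be dehydrogenated to the C5=C10 enone, C6 reduced, C11 homologated by one carbon and C3 oxidised; the C10–H centre is made only to be destroyed.
- Comparison: a concerted cycloaddition with a known catalyst class is at least as dependable mechanistically as the homoenolate closure. The extra redox and homologation steps make the count no shorter, and the main uncertainty sits in the strategy-bearing step.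

**Alternative 3:** The cut is C4–C5.
- Forward step: BF3·OEt2 opens the methyl-substituted oxirane of the hydrindenyl epoxy alcohol A6 at tertiary C4, and the alkenyl carbon C5 migrates from the carbinol carbon C3 to C4 (semipinacol shift). The cyclopentene expands to ring A and gives ketol A7.
- In its favour: the shift is stereospecific (inversion at C4, anti to the departing oxygen), so C4 derives from an epoxide that a directed or asymmetric epoxidation can set. This answers the weakest point of the chosen plan and is better on that score. It also delivers the C3 ketone and free C19–OH together, without Wacker oxidation, cyclopropanation or PMB removal, so it is shorter after the key step.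
- Against it here: A6 needs a cyclopentenone fused to ring B and an addition/epoxidation sequence at C3/C4 whose relation to the remote C8/C9 centres again has no adjacent control element. Under the Lewis acid, migration of C2 instead of C5, epoxide isomerisation and ionisation of the allylic C6 ether can compete. A7 is a retro-aldol-prone ketol formed under acid.
- Comparison: both plans close ring A late on an intact ring B; the cationic shift is stereospecific but less tolerant of the allylic functionality than the neutral palladium coupling; A7 is closer to the target than 29, but A6 is probably further from commercial material than 28.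

Key step: step 19

## Route

Step 1
Reactants: 1 prop-2-yn-1-ol
Product: 2 1-methoxy-4-[(prop-2-yn-1-yloxy)methyl]benzene
Conditions: NaH, PMBCl, Bu4NI (cat.), THF/DMF, 0 °C → rt
Reagents that add atoms: 4-methoxybenzyl chloride COc1ccc(CCl)cc1
Why: Williamson etherification of the alkoxide with the benzylic chloride; one equivalent of base leaves the alkyne C–H untouched.

Step 2
Reactants: 2 1-methoxy-4-[(prop-2-yn-1-yloxy)methyl]benzene
Product: 4 methyl 4-[(4-methoxybenzyl)oxy]but-2-ynoate, via lithium acetylide 3 (not isolated)
Conditions: n-BuLi, THF, −78 °C; ClCO2Me, −78 → 0 °C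
Reagents that add atoms: methyl chloroformate COC(=O)Cl
Why: Deprotonation of the terminal alkyne and C-acylation of the acetylide with the chloroformate gives the ynoate.

Step 3
Reactants: 4 methyl 4-[(4-methoxybenzyl)oxy]but-2-ynoate
Product: 5 methyl (Z)-4-[(4-methoxybenzyl)oxy]-3-methylbut-2-enoate
Conditions: Me2CuLi (from CuI and MeLi), THF, −78 °C; MeOH quench at −78 °C
Reagents that add atoms: lithium dimethylcuprate C[Cu-]C.[Li+]
Why: Syn carbocupration of the ynoate and protonation with retention put methyl and hydrogen cis, so the oxymethyl group ends cis to the ester, i.e. the (Z)-enoate; the low temperature prevents isomerisation of the alkenylcopper through an allenoate.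

Step 4
Reactants: 5 methyl (Z)-4-[(4-methoxybenzyl)oxy]-3-methylbut-2-enoate
Product: 6 (Z)-4-[(4-methoxybenzyl)oxy]-3-methylbut-2-en-1-ol
Conditions: DIBAL-H (2.2 equiv), CH2Cl2, −78 °C; Rochelle salt work-up
Reagents that add atoms: none
Why: 1,2-Reduction of the enoate by the aluminium hydride gives the allylic alcohol without touching the alkene geometry.

Step 5
Reactants: 7 2-[(tert-butyldimethylsilyl)oxy]ethan-1-ol
Product: 8 2-[(tert-butyldimethylsilyl)oxy]ethyl trifluoromethanesulfonate
Conditions: Tf2O, 2,6-lutidine, CH2Cl2, −78 °C; used at once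
Reagents that add atoms: trifluoromethanesulfonic anhydride O=S(=O)(OS(=O)(=O)C(F)(F)F)C(F)(F)F
Why: O-Sulfonylation of the primary alcohol with a hindered base; the triflate is chosen because the corresponding iodide is too sluggish for forming a quaternary carbon.

Step 6
Reactants: 9 2-methylcyclohex-2-en-1-one
Product: 11 (S)-[(2,3-dimethylcyclohex-1-en-1-yl)oxy]trimethylsilane, via dimethylaluminium enolate 10 (not isolated)
Conditions: Me3Al, Cu(O2CC4H3S) (CuTC, 2 mol%), chiral binaphthol-derived phosphoramidite (4 mol%), Et2O, −30 °C; then TMSOTf, THF, −30 → 0 °C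
Reagents that add atoms: trimethylaluminium C[Al](C)C; trimethylsilyl trifluoromethanesulfonate C[Si](C)(C)OS(=O)(=O)C(F)(F)F
Why: Copper–phosphoramidite catalysed asymmetric conjugate addition of the methylaluminium reagent sets C8 as (S) under catalyst control (the ligand enantiomer is chosen accordingly); the regiodefined aluminium enolate is trapped on oxygen as the silyl enol ether.

Step 7
Reactants: 11 (S)-[(2,3-dimethylcyclohex-1-en-1-yl)oxy]trimethylsilane; 8 2-[(tert-butyldimethylsilyl)oxy]ethyl trifluoromethanesulfonate
Product: 13 (2R,3S)-2-{2-[(tert-butyldimethylsilyl)oxy]ethyl}-2,3-dimethylcyclohexan-1-one, via lithium enolate 12 (not isolated)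
Conditions: MeLi, THF, 0 °C; then 8, THF/DMPU, −78 → −20 °C
Reagents that add atoms: none
Why: MeLi cleaves the silyl enol ether to the regiodefined tetrasubstituted lithium enolate, which is C-alkylated by the primary triflate (enolate alkylation); the electrophile enters anti to the adjacent C8 methyl group, so the chain ends trans to it and the two methyl groups cis (C9 R).

Step 8
Reactants: 13 (2R,3S)-2-{2-[(tert-butyldimethylsilyl)oxy]ethyl}-2,3-dimethylcyclohexan-1-one
Product: 14 (5S,6R)-6-{2-[(tert-butyldimethylsilyl)oxy]ethyl}-5,6-dimethylcyclohex-2-en-1-one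
Conditions: IBX, 4-methoxypyridine N-oxide, DMSO, 25 → 45 °C
Reagents that add atoms: none
Why: IBX-mediated α,β-dehydrogenation of the ketone; only C5 carries α-hydrogens because C9 is quaternary, so a single enone can form.

Step 9
Reactants: 14 (5S,6R)-6-{2-[(tert-butyldimethylsilyl)oxy]ethyl}-5,6-dimethylcyclohex-2-en-1-one
Product: 15 C5,C6-epoxy ketone (epoxide on the face anti to the C8 methyl group)
Conditions: H2O2 (30% aq), NaOH (cat.), MeOH, 0 °C
Reagents that add atoms: hydrogen peroxide OO
Why: Weitz–Scheffer nucleophilic epoxidation of the enone; hydroperoxide should add to C6 anti to the C8 methyl group, but the epoxide configuration is lost in the next step.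

Step 10
Reactants: 15 C5,C6-epoxy ketone
Product: 16 (4R,5S)-4-{2-[(tert-butyldimethylsilyl)oxy]ethyl}-4,5-dimethylcyclohexane-1,3-dione
Conditions: Pd(PPh3)4 (5 mol%), dppe (5 mol%), toluene, 100 °C
Reagents that add atoms: none
Why: Palladium-catalysed isomerisation of an α,β-epoxy ketone to a β-diketone: zerovalent palladium opens the Cα–O bond, β-hydride elimination from C6–H and tautomerisation give the 1,3-dione; C8 and C9 are not involved.

Step 11
Reactants: 16 (4R,5S)-4-{2-[(tert-butyldimethylsilyl)oxy]ethyl}-4,5-dimethylcyclohexane-1,3-dione; 6 (Z)-4-[(4-methoxybenzyl)oxy]-3-methylbut-2-en-1-ol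
Product: 17 allyl vinylogous ester (O6 ether of 16 with the (Z)-allyl unit; C10 ketone)
Conditions: PPh3, DIAD, THF, 0 °C → rt
Reagents that add atoms: none
Why: Mitsunobu O-alkylation of the acidic 1,3-dione by the primary allylic alcohol; the oxygen remote from quaternary C9 should react, and either regioisomer would deliver the allyl unit to C5 in the next step.

Step 12
Reactants: 17 allyl vinylogous ester
Product: 18 (4R,5S)-4-{2-[(tert-butyldimethylsilyl)oxy]ethyl}-2-[(2S)-1-[(4-methoxybenzyl)oxy]-2-methylbut-3-en-2-yl]-4,5-dimethylcyclohexane-1,3-dione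
Conditions: mesitylene, NaHCO3 (solid), 165 °C, sealed tube
Reagents that add atoms: none
Why: Thermal Claisen rearrangement ([3,3]) forms C4–C5 and the quaternary C4. In the chair transition state the allyl substituent cis to the O–CH2 group lies over ring B, so bonding should occur on the face opposite the cis C8/C9 methyl pair (the C9 chain can sit pseudoequatorial there); with the (Z)-ether this places CH2OPMB over the ring and gives (4S), while C5 stays epimerisable. This is substrate control and the least secure stereochemical element of the route.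

Step 13
Reactants: 18 Claisen dione
Product: 22 β-triflyloxy enone (C10–OTf, C5=C10, C6 ketone), via O6 triethylsilyl enol ether 19 (not isolated), via potassium dienolate 20 (not isolated), via dienyl triflate 21 (not isolated)
Conditions: TESCl, Et3N, DMAP (cat.), CH2Cl2, 0 °C; KHMDS, THF, −78 °C, then N-(5-chloropyridin-2-yl)triflimide, −78 → −20 °C; 0.5 M HCl, THF, 0 °C
Reagents that add atoms: N-(5-chloropyridin-2-yl)bis(trifluoromethanesulfonyl)imide O=S(=O)(N(c1ccc(Cl)cn1)S(=O)(=O)C(F)(F)F)C(F)(F)F
Why: O-Silylation of the dione should take the less hindered O6; the vinylogous silyl ester has no α'-hydrogen (C9 is quaternary), so the base removes a γ-hydrogen at C7 and the linear dienolate is O-sulfonylated at O10 (enol triflate formation). Mild acid hydrolyses only the silyl dienol ether, returning the C6 ketone with the triflate on the hindered oxygen.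

Step 14
Reactants: 22 β-triflyloxy enone
Product: 23 (6S)-allylic alcohol (C6–OH, C10–OTf)
Conditions: (R)-2-methyl-CBS-oxazaborolidine (20 mol%), catecholborane, toluene, −78 °C
Reagents that add atoms: none
Why: CBS reduction of the enone carbonyl; with the tetrasubstituted alkenyl arm acting as the large group the (R)-catalyst should deliver hydride to give (6S), and catecholborane does not hydroborate the vinyl group at this temperature.

Step 15
Reactants: 23 (6S)-allylic alcohol
Product: 24 C6 TBS ether (enol triflate with vinyl group on C4)
Conditions: TBSOTf, 2,6-lutidine, CH2Cl2, −78 → 0 °C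
Reagents that add atoms: tert-butyldimethylsilyl trifluoromethanesulfonate CC(C)(C)[Si](C)(C)OS(=O)(=O)C(F)(F)F
Why: Silylation of the hindered secondary alcohol with the silyl triflate; the free alcohol would otherwise bind palladium and be oxidised in later steps.

Step 16
Reactants: 24 C6 TBS ether
Product: 25 methyl ketone (C3 ketone; C4 bears acetyl, methyl and CH2OPMB)
Conditions: PdCl2 (10 mol%), Cu(OAc)2 (20 mol%), O2 (1 atm), DMA/H2O (7:1), 25 °C
Reagents that add atoms: water O
Why: Wacker–Tsuji oxidation of the terminal vinyl group with Markovnikov delivery of oxygen to C3; the tetrasubstituted alkenyl triflate is too hindered and electron-poor to react with divalent palladium.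

Step 17
Reactants: 25 methyl ketone
Product: 26 trimethylsilyl enol ether of 25
Conditions: TMSOTf, Et3N, CH2Cl2, 0 °C
Reagents that add atoms: trimethylsilyl trifluoromethanesulfonate C[Si](C)(C)OS(=O)(=O)C(F)(F)F
Why: Soft enolisation and O-silylation; C4 is quaternary, so only the methyl side can enolise and a single silyl enol ether forms.

Step 18
Reactants: 26 trimethylsilyl enol ether
Product: 28 cyclopropanol enol triflate (key-step precursor), via siloxycyclopropane 27 (not isolated)
Conditions: Et2Zn, CH2I2, CH2Cl2, 0 °C; then K2CO3 (cat.), MeOH, 0 °C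
Reagents that add atoms: diiodomethane C(I)I
Why: Simmons–Smith cyclopropanation (Furukawa conditions) of the electron-rich silyl enol ether, which reacts far faster than the electron-poor alkenyl triflate; mild methanolysis of the trimethylsilyl ether frees the tertiary cyclopropanol and leaves both TBS ethers in place.

Step 19
Reactants: 28 cyclopropanol enol triflate
Product: 29 protected bicyclic ketone (ring A closed; C3 ketone, C5=C10)
Conditions: Pd(OAc)2 (10 mol%), XPhos (20 mol%), Cs2CO3 (2 equiv), toluene, 80 °C
Reagents that add atoms: none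
Why: Pd(OAc)2 is reduced in the flask to zerovalent palladium, which adds oxidatively to the C10–OTf bond; the cyclopropanol, deprotonated by Cs2CO3, then displaces triflate on divalent palladium to give a six-membered palladium alkoxide chelate. β-Carbon elimination, driven by release of ring strain, cleaves a C3–CH2 bond (the two methylenes are equivalent, so there is no regiochemical issue), unveils the C3 ketone and leaves palladium on C1 in a seven-membered alkyl(alkenyl)palladacycle. C(sp3)–C(sp2) reductive elimination forms C1–C10 and closes ring A. The closest known reaction type is the palladium-catalysed ring-opening cross-coupling of cyclopropanols with aryl and alkenyl halides or triflates, used here intramolecularly. Mode of closure: a six-membered carbocycle forms by reductive elimination onto the alkenyl carbon, with C5=C10 endocyclic to both rings, so there is no exo/endo alternative. No stereocentre is created, and none can be lost: C4 is quaternary and the ketone can enolise only toward C2. The selectivity needed is reductive elimination over β-hydride elimination from C2 of the palladium homoenolate; the bulky electron-rich biaryl phosphine, which speeds reductive elimination, and the chelated intramolecular arrangement that holds C1 and C10 cis on palladium should secure it.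

Step 20
Reactants: 29 protected bicyclic ketone
Product: 30 C19 ketol
Conditions: DDQ, CH2Cl2/pH 7 buffer (10:1), 0 °C
Reagents that add atoms: none
Why: Oxidative cleavage of the PMB ether by DDQ under buffered conditions; silyl ethers, the ketone and the tetrasubstituted alkene are inert, and the neutral medium avoids retro-aldol loss of C19.

Step 21
Reactants: 31 3-(4-hydroxyphenyl)propanoic acid
Product: 33 3-{4-[(tert-butyldimethylsilyl)oxy]phenyl}propanoic acid, via bis-silyl derivative 32 (not isolated)
Conditions: TBSCl (2.5 equiv), imidazole, DMF, rt; then AcOH/THF/H2O, rt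
Reagents that add atoms: tert-butyldimethylsilyl chloride CC(C)(C)[Si](C)(C)Cl
Why: Exhaustive silylation followed by selective hydrolysis of the labile silyl ester; the aryl silyl ether is stable to mild aqueous acid.

Step 22
Reactants: 30 C19 ketol; 33 3-{4-[(tert-butyldimethylsilyl)oxy]phenyl}propanoic acid
Product: 34 C19 ester
Conditions: EDC·HCl, DMAP (cat.), CH2Cl2, 0 °C → rt
Reagents that add atoms: none
Why: Steglich-type carbodiimide esterification of the primary neopentyl alcohol; the weakly basic medium should acylate faster than the ketol can fragment, and the resulting β-acyloxy ketone cannot eliminate because C4 has no hydrogen.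

Step 23
Reactants: 34 C19 ester
Product: 35 C12 primary alcohol
Conditions: CSA (10 mol%), MeOH/CH2Cl2 (1:1), 0 °C
Reagents that add atoms: none
Why: Acid-catalysed methanolysis removes the unhindered primary TBS ether selectively; the crowded secondary O6 ether and the aryl silyl ether (labile to base and fluoride, not to mild acid) should survive.

Step 24
Reactants: 35 C12 primary alcohol
Product: 36 C12 primary iodide
Conditions: I2, PPh3, imidazole, CH2Cl2, 0 °C
Reagents that add atoms: iodine [I][I]
Why: Appel-type iodination of the primary alcohol by displacement of the oxyphosphonium ion; ketone, ester and silyl ethers are unaffected.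

Step 25
Reactants: 36 C12 primary iodide; 37 4-bromofuran-2(5H)-one
Product: 39 bis-silylated butenolide, via alkylzinc iodide 38 (not isolated)
Conditions: Zn dust, LiCl, THF, 40 °C; then 37, Pd2(dba)3 (2.5 mol%), SPhos (10 mol%), THF, 25 °C
Reagents that add atoms: none
Why: Zinc insertion into the primary iodide gives an alkylzinc reagent that tolerates the ketone and the ester; Negishi coupling with the vinylogous acyl bromide forms C12–C13, and the non-basic organozinc does not deprotonate the butenolide.

Step 26
Reactants: 39 bis-silylated butenolide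
Product: 40 target CNP0301014.1
Conditions: HF·pyridine, THF, 0 °C → rt
Reagents that add atoms: none
Why: Fluoride-mediated desilylation under acidic, non-basic conditions frees the C6 alcohol and the phenol without harming the butenolide, the ester or the β,γ-unsaturated ketone.

## Compound list

1 | prop-2-yn-1-ol | C#CCO | starting material
2 | 1-methoxy-4-[(prop-2-yn-1-yloxy)methyl]benzene | C#CCOCc1ccc(OC)cc1 | intermediate
3 | lithium acetylide of 2 | [Li]C#CCOCc1ccc(OC)cc1 | intermediate (not isolated)
4 | methyl 4-[(4-methoxybenzyl)oxy]but-2-ynoate | COC(=O)C#CCOCc1ccc(OC)cc1 | intermediate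
5 | methyl (Z)-4-[(4-methoxybenzyl)oxy]-3-methylbut-2-enoate | COC(=O)/C=C(/C)COCc1ccc(OC)cc1 | intermediate
6 | (Z)-4-[(4-methoxybenzyl)oxy]-3-methylbut-2-en-1-ol | OC/C=C(/C)COCc1ccc(OC)cc1 | intermediate
7 | 2-[(tert-butyldimethylsilyl)oxy]ethan-1-ol | OCCO[Si](C)(C)C(C)(C)C | starting material
8 | 2-[(tert-butyldimethylsilyl)oxy]ethyl trifluoromethanesulfonate | CC(C)(C)[Si](C)(C)OCCOS(=O)(=O)C(F)(F)F | intermediate
9 | 2-methylcyclohex-2-en-1-one | CC1=CCCCC1=O | starting material
10 | dimethylaluminium (S)-2,3-dimethylcyclohex-1-en-1-olate | C[C@H]1CCCC(O[Al](C)C)=C1C | intermediate (not isolated)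
11 | (S)-[(2,3-dimethylcyclohex-1-en-1-yl)oxy]trimethylsilane | C[C@H]1CCCC(O[Si](C)(C)C)=C1C | intermediate
12 | lithium (S)-2,3-dimethylcyclohex-1-en-1-olate | C[C@H]1CCCC([O-])=C1C.[Li+] | intermediate (not isolated)
13 | (2R,3S)-2-{2-[(tert-butyldimethylsilyl)oxy]ethyl}-2,3-dimethylcyclohexan-1-one | C[C@H]1CCCC(=O)[C@]1(C)CCO[Si](C)(C)C(C)(C)C | intermediate
14 | (5S,6R)-6-{2-[(tert-butyldimethylsilyl)oxy]ethyl}-5,6-dimethylcyclohex-2-en-1-one | C[C@H]1CC=CC(=O)[C@]1(C)CCO[Si](C)(C)C(C)(C)C | intermediate
15 | C5,C6-epoxide of 14, oxygen anti to the C8 methyl group (3-{2-[(TBS)oxy]ethyl}-3,4-dimethyl-7-oxabicyclo[4.1.0]heptan-2-one) | C[C@H]1C[C@@H]2O[C@@H]2C(=O)[C@]1(C)CCO[Si](C)(C)C(C)(C)C | intermediate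
16 | (4R,5S)-4-{2-[(tert-butyldimethylsilyl)oxy]ethyl}-4,5-dimethylcyclohexane-1,3-dione | C[C@H]1CC(=O)CC(=O)[C@]1(C)CCO[Si](C)(C)C(C)(C)C | intermediate
17 | (5S,6R)-6-{2-[(TBS)oxy]ethyl}-3-{[(2Z)-4-(PMB-oxy)-3-methylbut-2-en-1-yl]oxy}-5,6-dimethylcyclohex-2-en-1-one | C[C@H]1CC(OC/C=C(/C)COCc2ccc(OC)cc2)=CC(=O)[C@]1(C)CCO[Si](C)(C)C(C)(C)C | intermediate
18 | (4R,5S)-4-{2-[(TBS)oxy]ethyl}-2-[(2S)-1-(PMB-oxy)-2-methylbut-3-en-2-yl]-4,5-dimethylcyclohexane-1,3-dione (C2 of the ring epimerisable, left undefined) | C[C@H]1CC(=O)C([C@@](C)(COCc2ccc(OC)cc2)C=C)C(=O)[C@]1(C)CCO[Si](C)(C)C(C)(C)C | intermediate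
19 | O6 triethylsilyl enol ether of 18 (C5=C6, C10 ketone) | C[C@H]1CC(O[Si](CC)(CC)CC)=C([C@@](C)(COCc2ccc(OC)cc2)C=C)C(=O)[C@]1(C)CCO[Si](C)(C)C(C)(C)C | intermediate (not isolated)
20 | potassium dienolate of 19 (C6=C7, C5=C10, O10 anionic) | C[C@H]1C=C(O[Si](CC)(CC)CC)C([C@@](C)(COCc2ccc(OC)cc2)C=C)=C([O-])[C@]1(C)CCO[Si](C)(C)C(C)(C)C.[K+] | intermediate (not isolated)
21 | dienyl triflate (C10–OTf, C6–OTES, C5=C10 and C6=C7) | C[C@H]1C=C(O[Si](CC)(CC)CC)C([C@@](C)(COCc2ccc(OC)cc2)C=C)=C(OS(=O)(=O)C(F)(F)F)[C@]1(C)CCO[Si](C)(C)C(C)(C)C | intermediate (not isolated)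
22 | (5S,6R)-6-{2-[(TBS)oxy]ethyl}-2-[(2S)-1-(PMB-oxy)-2-methylbut-3-en-2-yl]-5,6-dimethyl-3-oxocyclohex-1-en-1-yl trifluoromethanesulfonate | C[C@H]1CC(=O)C([C@@](C)(COCc2ccc(OC)cc2)C=C)=C(OS(=O)(=O)C(F)(F)F)[C@]1(C)CCO[Si](C)(C)C(C)(C)C | intermediate
23 | (3S,5S,6R)-3-hydroxy analogue of 22 (halimane 6S alcohol) | C[C@H]1C[C@H](O)C([C@@](C)(COCc2ccc(OC)cc2)C=C)=C(OS(=O)(=O)C(F)(F)F)[C@]1(C)CCO[Si](C)(C)C(C)(C)C | intermediate
24 | C6 TBS ether of 23 | C[C@H]1C[C@H](O[Si](C)(C)C(C)(C)C)C([C@@](C)(COCc2ccc(OC)cc2)C=C)=C(OS(=O)(=O)C(F)(F)F)[C@]1(C)CCO[Si](C)(C)C(C)(C)C | intermediate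
25 | methyl ketone: as 24 with the C4 vinyl group replaced by acetyl (C4 S) | C[C@H]1C[C@H](O[Si](C)(C)C(C)(C)C)C([C@@](C)(COCc2ccc(OC)cc2)C(C)=O)=C(OS(=O)(=O)C(F)(F)F)[C@]1(C)CCO[Si](C)(C)C(C)(C)C | intermediate
26 | trimethylsilyl enol ether of 25 (C3(OTMS)=CH2) | C[C@H]1C[C@H](O[Si](C)(C)C(C)(C)C)C([C@@](C)(COCc2ccc(OC)cc2)C(=C)O[Si](C)(C)C)=C(OS(=O)(=O)C(F)(F)F)[C@]1(C)CCO[Si](C)(C)C(C)(C)C | intermediate
27 | 1-(trimethylsilyloxy)cyclopropyl analogue (TMS ether of 28) | C[C@H]1C[C@H](O[Si](C)(C)C(C)(C)C)C([C@@](C)(COCc2ccc(OC)cc2)C2(O[Si](C)(C)C)CC2)=C(OS(=O)(=O)C(F)(F)F)[C@]1(C)CCO[Si](C)(C)C(C)(C)C | intermediate (not isolated)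
28 | cyclopropanol enol triflate: ring B cyclohexene with C10–OTf, C5 bearing (S)-C4 (methyl, CH2OPMB, 1-hydroxycyclopropyl), (6S)-OTBS, (8S)-methyl, (9R)-methyl and CH2CH2OTBS | C[C@H]1C[C@H](O[Si](C)(C)C(C)(C)C)C([C@@](C)(COCc2ccc(OC)cc2)C2(O)CC2)=C(OS(=O)(=O)C(F)(F)F)[C@]1(C)CCO[Si](C)(C)C(C)(C)C | intermediate
29 | (1S,5R,6S,8S)-8-[(TBS)oxy]-5-{2-[(TBS)oxy]ethyl}-1-[(PMB-oxy)methyl]-1,5,6-trimethyl-3,4,5,6,7,8-hexahydronaphthalen-2(1H)-one | C[C@H]1C[C@H](O[Si](C)(C)C(C)(C)C)C2=C(CCC(=O)[C@]2(C)COCc2ccc(OC)cc2)[C@]1(C)CCO[Si](C)(C)C(C)(C)C | intermediate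
30 | C19 ketol: 29 with CH2OH in place of CH2OPMB | C[C@H]1C[C@H](O[Si](C)(C)C(C)(C)C)C2=C(CCC(=O)[C@]2(C)CO)[C@]1(C)CCO[Si](C)(C)C(C)(C)C | intermediate
31 | 3-(4-hydroxyphenyl)propanoic acid | OC(=O)CCc1ccc(O)cc1 | starting material
32 | tert-butyldimethylsilyl 3-{4-[(tert-butyldimethylsilyl)oxy]phenyl}propanoate | CC(C)(C)[Si](C)(C)OC(=O)CCc1ccc(O[Si](C)(C)C(C)(C)C)cc1 | intermediate (not isolated)
33 | 3-{4-[(tert-butyldimethylsilyl)oxy]phenyl}propanoic acid | OC(=O)CCc1ccc(O[Si](C)(C)C(C)(C)C)cc1 | intermediate
34 | C19 ester of 30 with 33 (O6 and O12 as TBS ethers) | C[C@H]1C[C@H](O[Si](C)(C)C(C)(C)C)C2=C(CCC(=O)[C@]2(C)COC(=O)CCc2ccc(O[Si](C)(C)C(C)(C)C)cc2)[C@]1(C)CCO[Si](C)(C)C(C)(C)C | intermediate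
35 | C12 primary alcohol (34 without the O12 silyl group) | C[C@H]1C[C@H](O[Si](C)(C)C(C)(C)C)C2=C(CCC(=O)[C@]2(C)COC(=O)CCc2ccc(O[Si](C)(C)C(C)(C)C)cc2)[C@]1(C)CCO | intermediate
36 | C12 primary iodide | C[C@H]1C[C@H](O[Si](C)(C)C(C)(C)C)C2=C(CCC(=O)[C@]2(C)COC(=O)CCc2ccc(O[Si](C)(C)C(C)(C)C)cc2)[C@]1(C)CC[I] | intermediate
37 | 4-bromofuran-2(5H)-one | BrC1=CC(=O)OC1 | starting material
38 | C12 alkylzinc iodide | C[C@H]1C[C@H](O[Si](C)(C)C(C)(C)C)C2=C(CCC(=O)[C@]2(C)COC(=O)CCc2ccc(O[Si](C)(C)C(C)(C)C)cc2)[C@]1(C)CC[Zn][I] | intermediate (not isolated)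
39 | target with O6 and the phenol as TBS ethers | C[C@H]1C[C@H](O[Si](C)(C)C(C)(C)C)C2=C(CCC(=O)[C@]2(C)COC(=O)CCc2ccc(O[Si](C)(C)C(C)(C)C)cc2)[C@]1(C)CCC1=CC(=O)OC1 | intermediate
40 | CNP0301014.1, (4S,6S,8S,9R)-6-hydroxy-3-oxohalima-5(10),13-dien-15,16-olid-19-yl 3-(4-hydroxyphenyl)propanoate | C[C@H]1C[C@H](O)C2=C(CCC(=O)[C@]2(C)COC(=O)CCc2ccc(O)cc2)[C@]1(C)CCC1=CC(=O)OC1 | target

## Step count and risks

Total step count: 26. Longest linear sequence: 20 steps from 9 (steps 6–20 and 22–26); the branches from 1 (4 steps), 7 (1 step) and 31 (1 step) join at steps 11, 7 and 22.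

Least certain steps:

**Step 19 (key step).** β-Hydride elimination from the palladium homoenolate may outrun the ring-closing reductive elimination. Alternatively, oxidative addition to the crowded tetrasubstituted triflate may be so slow that the cyclopropanol is consumed by base-induced ring opening. The fallback changes the bond-forming mechanism. It sets out from 28: electrophilic ring opening with N-iodosuccinimide gives the β-iodo ketone F1 (C1–I, C3 ketone, triflate intact). An intramolecular nickel-catalysed reductive cross-electrophile coupling of the alkyl iodide with the alkenyl triflate (NiBr2(dme), 4,4'-di-tert-butyl-2,2'-bipyridine, Zn, DMA) then forms C1–C10 and comes back to the route at 29.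

**Step 12 (Claisen).** Facial selectivity at C5 may be poor, giving both C4 epimers, and ionisation–recombination may compete at the high temperature. The fallback replaces substrate control by chirality transfer. It sets out from 6 and 16. MnO2 oxidation of 6 gives the (Z)-enal F2. Catalytic asymmetric addition of Me2Zn (chiral amino alcohol ligand) gives the (R,Z)-secondary allylic alcohol F3. Mitsunobu etherification of 16 with F3, with inversion, gives the vinylogous ester F4 whose oxygen-bearing carbon is (S). On heating, the methyl group on that carbon takes the equatorial site of the transition state; this fixes which face of the allyl terminus bonds to C5 whatever ring face is used, and gives the (E)-propenyl dione F5 with (4S). Ethenolysis (second-generation Hoveyda–Grubbs catalyst, ethylene) trims propenyl to vinyl and comes back at 18.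

**Step 13 (triflate on O10).** Silylation may occur on the wrong oxygen, or O-sulfonylation of the crowded dienolate may be slow, so that the triflate ends on O6 or the dienolate is consumed otherwise.

**Step 14 (CBS reduction).** The intrinsic bias of the ring (hydride delivery leading to OH cis to the C8 methyl group) may oppose the catalyst, a mismatched case, and erode the selectivity. The fallback uses the substrate bias and then inverts. It sets out from 22: Luche reduction (NaBH4, CeCl3, MeOH) gives the (6R)-alcohol F6; Mitsunobu inversion with 4-nitrobenzoic acid gives the (6S)-ester F7; methanolysis (K2CO3, MeOH, 0 °C) comes back at 23.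

**Step 16 (Wacker oxidation).** Oxidation of the neopentyl vinyl group may be slow, palladium bound to the homoallylic ether oxygen may steer oxygen to the terminal carbon, and acid formed in the medium may cleave the primary silyl ether. The fallback builds the methyl ketone stepwise. It sets out from 24: OsO4 (cat.)/NaIO4 with 2,6-lutidine cleaves the vinyl group to the aldehyde F8; MeMgBr (THF, −78 °C) gives the secondary alcohol F9; Dess–Martin oxidation comes back at 25.

## Further compounds

F1 | step 19 | β-iodo ketone from ring opening of 28 (C1–I, C3 ketone, C10–OTf) | C[C@H]1C[C@H](O[Si](C)(C)C(C)(C)C)C([C@@](C)(COCc2ccc(OC)cc2)C(=O)CC[I])=C(OS(=O)(=O)C(F)(F)F)[C@]1(C)CCO[Si](C)(C)C(C)(C)C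
F2 | step 12 | (Z)-4-[(4-methoxybenzyl)oxy]-3-methylbut-2-enal | O=C/C=C(/C)COCc1ccc(OC)cc1
F3 | step 12 | (2R,3Z)-5-[(4-methoxybenzyl)oxy]-4-methylpent-3-en-2-ol | C[C@@H](O)/C=C(/C)COCc1ccc(OC)cc1
F4 | step 12 | vinylogous ester of 16 with the (2S,3Z)-5-(PMB-oxy)-4-methylpent-3-en-2-yl group on O6 | C[C@H]1CC(O[C@@H](C)/C=C(/C)COCc2ccc(OC)cc2)=CC(=O)[C@]1(C)CCO[Si](C)(C)C(C)(C)C
F5 | step 12 | (E)-propenyl analogue of 18 (C4 S) | C[C@H]1CC(=O)C([C@@](C)(COCc2ccc(OC)cc2)/C=C/C)C(=O)[C@]1(C)CCO[Si](C)(C)C(C)(C)C
F6 | step 14 | (6R)-epimer of 23 | C[C@H]1C[C@@H](O)C([C@@](C)(COCc2ccc(OC)cc2)C=C)=C(OS(=O)(=O)C(F)(F)F)[C@]1(C)CCO[Si](C)(C)C(C)(C)C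
F7 | step 14 | (6S)-4-nitrobenzoate of 23 | C[C@H]1C[C@H](OC(=O)c2ccc(cc2)[N+](=O)[O-])C([C@@](C)(COCc2ccc(OC)cc2)C=C)=C(OS(=O)(=O)C(F)(F)F)[C@]1(C)CCO[Si](C)(C)C(C)(C)C
F8 | step 16 | C3 aldehyde from cleavage of the vinyl group of 24 | C[C@H]1C[C@H](O[Si](C)(C)C(C)(C)C)C([C@@](C)(COCc2ccc(OC)cc2)C=O)=C(OS(=O)(=O)C(F)(F)F)[C@]1(C)CCO[Si](C)(C)C(C)(C)C
F9 | step 16 | C3 secondary alcohol (methyl adduct of F8, carbinol configuration undefined) | C[C@H]1C[C@H](O[Si](C)(C)C(C)(C)C)C([C@@](C)(COCc2ccc(OC)cc2)C(C)O)=C(OS(=O)(=O)C(F)(F)F)[C@]1(C)CCO[Si](C)(C)C(C)(C)C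
A1 | alternative 1 | C5,C6-cis-diol with C9=C10 alkene and ring A in place (C3 configuration arbitrary) | C[C@H]1C[C@H](O)[C@]2(O)C(=C1C)CC[C@@H](O[Si](C)(C)C(C)(C)C)[C@]2(C)COCc1ccc(OC)cc1
A2 | alternative 1 | C6–C9 bridged lactone | C[C@H]1C[C@@H]2OC(=O)C[C@@]1(C)C1=C2[C@@](C)(COCc2ccc(OC)cc2)[C@H](O[Si](C)(C)C(C)(C)C)CC1
A3 | alternative 2 | ring A 1-(1-silyloxyvinyl)cyclohexene | C=C(O[Si](C)(C)C(C)(C)C)C1=CCC[C@@H](O[Si](C)(C)C(C)(C)C)[C@]1(C)COCc1ccc(OC)cc1
A4 | alternative 2 | (E)-2-methylbut-2-enal | C/C=C(\C)C=O
A5 | alternative 2 | bicyclic silyl enol ether aldehyde | C[C@H]1CC(O[Si](C)(C)C(C)(C)C)=C2[C@H](CC[C@@H](O[Si](C)(C)C(C)(C)C)[C@]2(C)COCc2ccc(OC)cc2)[C@]1(C)C=O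
A6 | alternative 3 | hydrindenyl epoxy alcohol (C3 configuration arbitrary) | C[C@H]1C[C@H](O[Si](C)(C)C(C)(C)C)C2=C(CC[C@]2(O)[C@@]2(C)CO2)[C@]1(C)CCOCc1ccc(OC)cc1
A7 | alternative 3 | ring A ketol | C[C@H]1C[C@H](O[Si](C)(C)C(C)(C)C)C2=C(CCC(=O)[C@]2(C)CO)[C@]1(C)CCOCc1ccc(OC)cc1
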